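**Plan**

- Numbering: lactone C1(=O), methyl-bearing C2, C3, ring carbon C4, exocyclic C5, stereocentre C6, chain C7–C17, 3-furyl ring on C17. The enabling feature is the C12–C13 single bond of the open chain, lying between the E alkenes C10=C11 and C14=C15 (a 1,5-diene), so that both of its carbons are allylic.
- Cuts: first C4=C5 (vinylogous aldol/elimination onto the intact butenolide ring), then C12–C13 (C12 allylic sulfone carbanion plus C13 allylic bromide), then C7–C8 and C10–CH3/C11–C12 in the sulfone arm and C14=C15 and C16–C17 in the furan arm.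
- Forward: the sulfone arm (steps 1–6) and the bromide arm (steps 7–12) are joined at C12–C13, the sulfonyl group is removed, C5 is raised to the aldehyde and the butenolide is attached last. No ring is formed in the route; the furan and the lactone ring are bought.
- Stereochemistry: C6 comes from (R)-3-bromo-2-methylpropan-1-ol (the descriptor becomes S by a priority change only). E-C10=C11 comes from syn-carboalumination, E-C14=C15 from a stabilised Wittig reaction, Z-C4=C5 from the E1cB elimination.

Key step: step 13

Remark: the target is read as the (5Z)-ylidene lactone with (6S) configuration and E geometry at C10=C11 and C14=C15; (4-bromobut-1-yn-1-yl)trimethylsilane and the two stabilised phosphoranes are taken as catalogue reagents; C12 of 19 and the two new centres of 25 arise as mixtures that converge later.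

**Route**

Step 1
Reactants: 1 (R)-3-bromo-2-methylpropan-1-ol
Product: 2 (R)-(3-bromo-2-methylpropoxy)(tert-butyl)dimethylsilane
Conditions: TBSCl, imidazole, CH2Cl2, 0 °C to rt
Reagents that add atoms: tert-butyldimethylsilyl chloride (TBSCl), CC(C)(C)[Si](C)(C)Cl
Why: Imidazole-promoted O-silylation of a primary alcohol is routine and does not touch the stereocentre or the primary bromide.

Step 2
Reactants: 3 (4-bromobut-1-yn-1-yl)trimethylsilane; 2 (R)-(3-bromo-2-methylpropoxy)(tert-butyl)dimethylsilane
Product: 5 tert-butyldimethyl{[(2S)-2-methyl-7-(trimethylsilyl)hept-6-yn-1-yl]oxy}silane, via [4-(trimethylsilyl)but-3-yn-1-yl]magnesium bromide 4 (not isolated)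
Conditions: 3, Mg, THF, rt to 40 °C; then 2, Li2CuCl4 (3 mol %), THF/NMP, 0 °C to rt
Reagents that add atoms: none
Why: A copper-catalysed alkyl–alkyl Grignard cross-coupling (Kochi coupling) should replace the primary bromide of 2 and form C7–C8, with the C-silyl group masking the acidic alkyne C–H and with C6, which is not a reacting centre, keeping its configuration.

Step 3
Reactants: 5 tert-butyldimethyl{[(2S)-2-methyl-7-(trimethylsilyl)hept-6-yn-1-yl]oxy}silane
Product: 6 tert-butyldimethyl{[(2S)-2-methylhept-6-yn-1-yl]oxy}silane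
Conditions: K2CO3 (cat.), MeOH, rt
Reagents that add atoms: none
Why: Base-catalysed methanolysis (protodesilylation) cleaves the C(sp)–Si bond selectively and should leave the primary TBS ether intact.

Step 4
Reactants: 6 tert-butyldimethyl{[(2S)-2-methylhept-6-yn-1-yl]oxy}silane
Product: 8 (2E,7S)-8-[(tert-butyldimethylsilyl)oxy]-3,7-dimethyloct-2-en-1-ol, via (E)-alkenyldimethylalane 7 (not isolated)
Conditions: Me3Al, Cp2ZrCl2 (25 mol %), CH2Cl2, 0 °C to rt; then (CH2O)n, THF, 0 °C to rt
Reagents that add atoms: trimethylaluminium, C[Al](C)C; paraformaldehyde (as formaldehyde), C=O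
Why: Negishi zirconium-catalysed carboalumination adds methyl and aluminium syn across the terminal alkyne with methyl on the internal carbon, and hydroxymethylation of the alkenylalane by formaldehyde proceeds with retention, which fixes the E geometry of C10=C11 and installs C12.

Step 5
Reactants: 8 (2E,7S)-8-[(tert-butyldimethylsilyl)oxy]-3,7-dimethyloct-2-en-1-ol
Product: 9 tert-butyl{[(2S,6E)-8-bromo-2,6-dimethyloct-6-en-1-yl]oxy}dimethylsilane
Conditions: CBr4, PPh3, CH2Cl2, 0 °C
Reagents that add atoms: carbon tetrabromide, BrC(Br)(Br)Br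
Why: The Appel reaction converts a primary allylic alcohol into the bromide under neutral conditions, without allylic transposition and without loss of the silyl ether.

Step 6
Reactants: 9 tert-butyl{[(2S,6E)-8-bromo-2,6-dimethyloct-6-en-1-yl]oxy}dimethylsilane
Product: 10 tert-butyl{[(2S,6E)-2,6-dimethyl-8-(phenylsulfonyl)oct-6-en-1-yl]oxy}dimethylsilane
Conditions: PhSO2Na, DMF, rt
Reagents that add atoms: sodium benzenesulfinate, [Na+].[O-]S(=O)c1ccccc1
Why: SN2 S-alkylation of the sulfinate by the primary allylic bromide is the standard entry to prenyl-type sulfones and should keep the E alkene.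

Step 7
Reactants: 11 furan-3-carbaldehyde (3-furaldehyde)
Product: 12 methyl (2E)-3-(furan-3-yl)prop-2-enoate
Conditions: Ph3P=CHCO2Me, CH2Cl2, rt
Reagents that add atoms: methyl (triphenylphosphoranylidene)acetate, COC(=O)C=P(c1ccccc1)(c1ccccc1)c1ccccc1
Why: Wittig olefination of an aromatic aldehyde with a stabilised ylide adds the two carbons C15 and C16 as an E acrylate.

Step 8
Reactants: 12 methyl (2E)-3-(furan-3-yl)prop-2-enoate
Product: 13 methyl 3-(furan-3-yl)propanoate
Conditions: NaBH4, NiCl2·6H2O (cat.), MeOH, 0 °C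
Reagents that add atoms: none
Why: Nickel boride conjugate reduction saturates only the electron-poor alkene of the enoate and should spare the aromatic furan and the ester.

Step 9
Reactants: 13 methyl 3-(furan-3-yl)propanoate
Product: 14 3-(furan-3-yl)propanal
Conditions: i-Bu2AlH (1.05 equiv), CH2Cl2, −78 °C; MeOH, then aqueous potassium sodium tartrate
Reagents that add atoms: none
Why: Partial reduction of an ester with i-Bu2AlH at −78 °C stops at the aluminium hemiacetal, which releases the aldehyde only on work-up.

Step 10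
Reactants: 14 3-(furan-3-yl)propanal
Product: 15 ethyl (2E)-5-(furan-3-yl)-2-methylpent-2-enoate
Conditions: Ph3P=C(CH3)CO2Et, toluene, 80 °C
Reagents that add atoms: ethyl 2-(triphenylphosphoranylidene)propanoate, CCOC(=O)C(C)=P(c1ccccc1)(c1ccccc1)c1ccccc1
Why: Wittig olefination with the α-methyl stabilised ylide is reliably E-selective and sets the C14=C15 geometry together with the C14 methyl group and C13.

Step 11
Reactants: 15 ethyl (2E)-5-(furan-3-yl)-2-methylpent-2-enoate
Product: 16 (2E)-5-(furan-3-yl)-2-methylpent-2-en-1-ol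
Conditions: i-Bu2AlH (2.2 equiv), CH2Cl2, −78 °C
Reagents that add atoms: none
Why: 1,2-Reduction of an enoate by i-Bu2AlH gives the allylic alcohol without touching alkene geometry or the furan.

Step 12
Reactants: 16 (2E)-5-(furan-3-yl)-2-methylpent-2-en-1-ol
Product: 17 3-[(3E)-5-bromo-4-methylpent-3-en-1-yl]furan
Conditions: CBr4, PPh3, CH2Cl2, −20 to 0 °C; used at once
Reagents that add atoms: carbon tetrabromide, BrC(Br)(Br)Br
Why: Appel bromination is acid-free, so the primary allylic bromide should form without SN2′ transposition and without damage to the acid-sensitive furan.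

Step 13
Reactants: 10 tert-butyl{[(2S,6E)-2,6-dimethyl-8-(phenylsulfonyl)oct-6-en-1-yl]oxy}dimethylsilane; 17 3-[(3E)-5-bromo-4-methylpent-3-en-1-yl]furan
Product: 19 tert-butyl{[(2S,6E,10E)-13-(furan-3-yl)-2,6,10-trimethyl-8-(phenylsulfonyl)trideca-6,10-dien-1-yl]oxy}dimethylsilane, via C12-lithiated sulfone 18 (not isolated)
Conditions: n-BuLi (1.05 equiv), THF, −78 °C; then 17, −78 to −20 °C
Reagents that add atoms: none
Why: n-BuLi removes a C12 proton of 10 to give the sulfonyl-stabilised allylic carbanion 18, which attacks the primary allylic carbon C13 of 17 in an SN2 displacement of bromide and so forms the C12–C13 bond at the centre of the 1,5-diene. The closest known reaction type is the allylation of lithiated prenyl-type aryl sulfones with allylic halides, the standard sulfone-carbanion coupling of polyprenoid chains. No ring is closed. The one new stereocentre, the sulfonyl-bearing C12, forms without control as an epimer mixture and is erased in step 14, while C6 lies far from the reacting site and keeps its configuration. The step needs α- rather than γ-alkylation of the ambident anion, which the sulfonyl group secures by holding charge and lithium at C12, and SN2 rather than SN2′ attack with both E alkenes kept, which the unhindered primary C13 terminus (against the substituted C15) and the low temperature secure. One equivalent of base at −78 °C limits the reaction to mono-alkylation, and the furan and the silyl ether are inert to the carbanion.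

Step 14
Reactants: 19 tert-butyl{[(2S,6E,10E)-13-(furan-3-yl)-2,6,10-trimethyl-8-(phenylsulfonyl)trideca-6,10-dien-1-yl]oxy}dimethylsilane
Product: 20 tert-butyl{[(2S,6E,10E)-13-(furan-3-yl)-2,6,10-trimethyltrideca-6,10-dien-1-yl]oxy}dimethylsilane
Conditions: PdCl2(dppp) (5 mol %), LiBHEt3 (2.2 equiv), THF, 0 °C
Reagents that add atoms: none
Why: In this palladium-catalysed reductive desulfonylation, zerovalent palladium formed in the flask ionises the allylic C–S bond to a π-allylpalladium that should take hydride at the less substituted terminus C12, so that C10=C11 stays trisubstituted and E.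

Step 15
Reactants: 20 tert-butyl{[(2S,6E,10E)-13-(furan-3-yl)-2,6,10-trimethyltrideca-6,10-dien-1-yl]oxy}dimethylsilane
Product: 21 (2S,6E,10E)-13-(furan-3-yl)-2,6,10-trimethyltrideca-6,10-dien-1-ol
Conditions: Bu4NF, THF, 0 °C to rt
Reagents that add atoms: none
Why: Fluoride-mediated cleavage of the Si–O bond is neutral enough for the furan and both trisubstituted alkenes.

Step 16
Reactants: 21 (2S,6E,10E)-13-(furan-3-yl)-2,6,10-trimethyltrideca-6,10-dien-1-ol
Product: 22 (2S,6E,10E)-13-(furan-3-yl)-2,6,10-trimethyltrideca-6,10-dienal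
Conditions: Dess–Martin periodinane, NaHCO3, CH2Cl2, 0 °C; used crude at once
Reagents that add atoms: none
Why: Buffered Dess–Martin oxidation is non-enolising, so the α-methyl aldehyde should form without epimerisation at C6 and without attack on the furan.

Step 17
Reactants: 23 3-methylfuran-2(5H)-one
Product: 24 tert-butyldimethyl[(3-methylfuran-2-yl)oxy]silane
Conditions: TBSOTf, Et3N, CH2Cl2, 0 °C
Reagents that add atoms: tert-butyldimethylsilyl trifluoromethanesulfonate, CC(C)(C)[Si](C)(C)OS(=O)(=O)C(F)(F)F
Why: Soft enolisation with O-silylation of the butenolide gives the aromatic 2-silyloxyfuran, the usual γ-nucleophile for vinylogous aldol chemistry.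

Step 18
Reactants: 22 (2S,6E,10E)-13-(furan-3-yl)-2,6,10-trimethyltrideca-6,10-dienal; 24 tert-butyldimethyl[(3-methylfuran-2-yl)oxy]silane
Product: 25 5-[(2S,6E,10E)-13-(furan-3-yl)-1-hydroxy-2,6,10-trimethyltrideca-6,10-dien-1-yl]-3-methylfuran-2(5H)-one (diastereomer mixture at ring C4 and carbinol C5)
Conditions: BF3·OEt2 (1.1 equiv), CH2Cl2, −78 °C
Reagents that add atoms: none
Why: In this vinylogous Mukaiyama aldol reaction the silyloxyfuran attacks the Lewis-acid-activated aldehyde through its γ-carbon to form the C4–C5 bond, and both new centres are left uncontrolled because step 19 makes them sp2, while the low temperature protects C6 and the 3-alkylfuran.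

Step 19
Reactants: 25 5-[(2S,6E,10E)-13-(furan-3-yl)-1-hydroxy-2,6,10-trimethyltrideca-6,10-dien-1-yl]-3-methylfuran-2(5H)-one
Product: 27 (5Z)-5-[(2S,6E,10E)-13-(furan-3-yl)-2,6,10-trimethyltrideca-6,10-dien-1-ylidene]-3-methylfuran-2(5H)-one, via C5 mesylate 26 (not isolated)
Conditions: MsCl, Et3N, CH2Cl2, −20 to 0 °C; then DBU, 0 °C
Reagents that add atoms: none
Why: Mesylation followed by E1cB elimination through the aromatic 2-oxidofuran should give the ylidene lactone, with Z favoured because the C6 substituent then lies on the ring-oxygen side away from C3–H, and the short cold exposure to base is chosen to keep C6 intact.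

**Compound list**

1 | (R)-3-bromo-2-methylpropan-1-ol | BrC[C@H](C)CO | starting material
2 | (R)-(3-bromo-2-methylpropoxy)(tert-butyl)dimethylsilane | BrC[C@H](C)CO[Si](C)(C)C(C)(C)C | intermediate
3 | (4-bromobut-1-yn-1-yl)trimethylsilane | C[Si](C)(C)C#CCCBr | starting material
4 | [4-(trimethylsilyl)but-3-yn-1-yl]magnesium bromide (not isolated) | C[Si](C)(C)C#CCC[Mg]Br | intermediate
5 | tert-butyldimethyl{[(2S)-2-methyl-7-(trimethylsilyl)hept-6-yn-1-yl]oxy}silane | C[Si](C)(C)C#CCCC[C@H](C)CO[Si](C)(C)C(C)(C)C | intermediate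
6 | tert-butyldimethyl{[(2S)-2-methylhept-6-yn-1-yl]oxy}silane | C#CCCC[C@H](C)CO[Si](C)(C)C(C)(C)C | intermediate
7 | {(1E,6S)-7-[(tert-butyldimethylsilyl)oxy]-2,6-dimethylhept-1-en-1-yl}dimethylalane (not isolated) | C[Al](C)/C=C(\C)CCC[C@H](C)CO[Si](C)(C)C(C)(C)C | intermediate
8 | (2E,7S)-8-[(tert-butyldimethylsilyl)oxy]-3,7-dimethyloct-2-en-1-ol | OC/C=C(\C)CCC[C@H](C)CO[Si](C)(C)C(C)(C)C | intermediate
9 | tert-butyl{[(2S,6E)-8-bromo-2,6-dimethyloct-6-en-1-yl]oxy}dimethylsilane | BrC/C=C(\C)CCC[C@H](C)CO[Si](C)(C)C(C)(C)C | intermediate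
10 | tert-butyl{[(2S,6E)-2,6-dimethyl-8-(phenylsulfonyl)oct-6-en-1-yl]oxy}dimethylsilane | O=S(=O)(C/C=C(\C)CCC[C@H](C)CO[Si](C)(C)C(C)(C)C)c1ccccc1 | intermediate
11 | furan-3-carbaldehyde | O=Cc1ccoc1 | starting material
12 | methyl (2E)-3-(furan-3-yl)prop-2-enoate | COC(=O)/C=C/c1ccoc1 | intermediate
13 | methyl 3-(furan-3-yl)propanoate | COC(=O)CCc1ccoc1 | intermediate
14 | 3-(furan-3-yl)propanal | O=CCCc1ccoc1 | intermediate
15 | ethyl (2E)-5-(furan-3-yl)-2-methylpent-2-enoate | CCOC(=O)/C(C)=C/CCc1ccoc1 | intermediate
16 | (2E)-5-(furan-3-yl)-2-methylpent-2-en-1-ol | OC/C(C)=C/CCc1ccoc1 | intermediate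
17 | 3-[(3E)-5-bromo-4-methylpent-3-en-1-yl]furan | BrC/C(C)=C/CCc1ccoc1 | intermediate
18 | {(2E,7S)-8-[(tert-butyldimethylsilyl)oxy]-3,7-dimethyl-1-(phenylsulfonyl)oct-2-en-1-yl}lithium (not isolated) | [Li]C(/C=C(\C)CCC[C@H](C)CO[Si](C)(C)C(C)(C)C)S(=O)(=O)c1ccccc1 | intermediate
19 | tert-butyl{[(2S,6E,10E)-13-(furan-3-yl)-2,6,10-trimethyl-8-(phenylsulfonyl)trideca-6,10-dien-1-yl]oxy}dimethylsilane (C8 epimers) | CC(C)(C)[Si](C)(C)OC[C@@H](C)CCC/C(C)=C/C(C/C(C)=C/CCc1ccoc1)S(=O)(=O)c1ccccc1 | intermediate
20 | tert-butyl{[(2S,6E,10E)-13-(furan-3-yl)-2,6,10-trimethyltrideca-6,10-dien-1-yl]oxy}dimethylsilane | CC(C)(C)[Si](C)(C)OC[C@@H](C)CCC/C(C)=C/CC/C(C)=C/CCc1ccoc1 | intermediate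
21 | (2S,6E,10E)-13-(furan-3-yl)-2,6,10-trimethyltrideca-6,10-dien-1-ol | OC[C@@H](C)CCC/C(C)=C/CC/C(C)=C/CCc1ccoc1 | intermediate
22 | (2S,6E,10E)-13-(furan-3-yl)-2,6,10-trimethyltrideca-6,10-dienal | O=C[C@@H](C)CCC/C(C)=C/CC/C(C)=C/CCc1ccoc1 | intermediate
23 | 3-methylfuran-2(5H)-one | CC1=CCOC1=O | starting material
24 | tert-butyldimethyl[(3-methylfuran-2-yl)oxy]silane | Cc1ccoc1O[Si](C)(C)C(C)(C)C | intermediate
25 | 5-[(2S,6E,10E)-13-(furan-3-yl)-1-hydroxy-2,6,10-trimethyltrideca-6,10-dien-1-yl]-3-methylfuran-2(5H)-one (diastereomer mixture) | CC1=CC(C(O)[C@@H](C)CCC/C(C)=C/CC/C(C)=C/CCc2ccoc2)OC1=O | intermediate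
26 | (2S,6E,10E)-13-(furan-3-yl)-2,6,10-trimethyl-1-(4-methyl-5-oxo-2,5-dihydrofuran-2-yl)trideca-6,10-dien-1-yl methanesulfonate (not isolated) | CC1=CC(C(OS(C)(=O)=O)[C@@H](C)CCC/C(C)=C/CC/C(C)=C/CCc2ccoc2)OC1=O | intermediate
27 | (5Z)-5-[(2S,6E,10E)-13-(furan-3-yl)-2,6,10-trimethyltrideca-6,10-dien-1-ylidene]-3-methylfuran-2(5H)-one | CC1=C/C(=C/[C@@H](C)CCC/C(C)=C/CC/C(C)=C/CCc2ccoc2)OC1=O | target

**Step count**

Total: 19 steps. Longest linear sequence: 12 steps (steps 1–6, 13–16, 18, 19).

**Steps most likely to fail**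

1. Step 19. The E1cB elimination may give poor Z/E selectivity at C4=C5, and reversible deprotonation at C6 of the extended dienyl lactone by the amidine base may erode the C6 configuration. The fallback sets out from 22 and comes back at 27, and it also bypasses the Lewis-acid aldol of step 18.
 - Aldehyde 22 is homologated with dimethyl (1-diazo-2-oxopropyl)phosphonate, K2CO3 and MeOH at 0 °C (Ohira–Bestmann reaction) to the terminal alkyne (3S,7E,11E)-14-(furan-3-yl)-3,7,11-trimethyltetradeca-7,11-dien-1-yne F1.
 - Separately, prop-2-yn-1-ol is taken by copper-catalysed methylmagnesiation–iodination (MeMgBr, CuI; then I2) to (Z)-3-iodo-2-methylprop-2-en-1-ol F2.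
 - MnO2 oxidises this to (Z)-3-iodo-2-methylprop-2-enal F3, and Pinnick oxidation (NaClO2, NaH2PO4, 2-methylbut-2-ene) then gives (Z)-3-iodo-2-methylprop-2-enoic acid F4.
 - F1 and F4 are joined with PdCl2(PPh3)2, CuI and Et3N in MeCN in a tandem Sonogashira coupling and 5-exo-dig lactonisation, which should deliver 27 directly. Anti addition of the carboxylate across the alkyne fixes the Z geometry, and C6 is never exposed to base next to a carbonyl-conjugated system.

2. Step 14. Hydride may be delivered to C10 instead of C12, moving the alkene to C11=C12, or the π-allyl intermediate may lose its E geometry by π–σ–π rotation. The fallback sets out from 19 and comes back at 20: Birch-type electron-transfer cleavage of the C–S bond with Li in EtNH2 at −78 °C, in which the allyl anion is protonated in the flask and no π-allyl metal species is involved. A simple 3-alkylfuran and a silyl ether are expected to survive these conditions. No new compound is made (F0).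

3. Step 2. Slow reaction at the β-branched primary bromide may let Grignard homocoupling and reduction or elimination of 2 compete with the cross-coupling. The fallback reverses the polarity, setting out from 2 and coming back at 6 (step 3 is then not needed).
 - 2 is converted with Mg in THF into (R)-{3-[(tert-butyldimethylsilyl)oxy]-2-methylpropyl}magnesium bromide F5.
 - F5 opens ethylene oxide (CuI cat., THF, −30 °C to rt) to give (S)-5-[(tert-butyldimethylsilyl)oxy]-4-methylpentan-1-ol F6.
 - I2, PPh3 and imidazole convert the alcohol into (S)-tert-butyl[(5-iodo-2-methylpentyl)oxy]dimethylsilane F7.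
 - SN2 alkylation of lithium acetylide–ethylenediamine complex in DMSO with F7 gives 6.

**Further compounds**

F1 | step 19 | (3S,7E,11E)-14-(furan-3-yl)-3,7,11-trimethyltetradeca-7,11-dien-1-yne | C#C[C@@H](C)CCC/C(C)=C/CC/C(C)=C/CCc1ccoc1
F2 | step 19 | (Z)-3-iodo-2-methylprop-2-en-1-ol | OC/C(C)=C\I
F3 | step 19 | (Z)-3-iodo-2-methylprop-2-enal | O=C/C(C)=C\I
F4 | step 19 | (Z)-3-iodo-2-methylprop-2-enoic acid | OC(=O)/C(C)=C\I
F0 | step 14 | none | none
F5 | step 2 | (R)-{3-[(tert-butyldimethylsilyl)oxy]-2-methylpropyl}magnesium bromide | Br[Mg]C[C@H](C)CO[Si](C)(C)C(C)(C)C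
F6 | step 2 | (S)-5-[(tert-butyldimethylsilyl)oxy]-4-methylpentan-1-ol | OCCC[C@H](C)CO[Si](C)(C)C(C)(C)C
F7 | step 2 | (S)-tert-butyl[(5-iodo-2-methylpentyl)oxy]dimethylsilane | ICCC[C@H](C)CO[Si](C)(C)C(C)(C)C
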